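I started from a comparison of the two feeds, which carries its own zero: a rate that counts substrate and coupling partner alike gives Monday's and Wednesday's nearly the same target, so a gap between them measures how unequally the two reagents count.

| flask | substrate | coupling partner | free catalyst | remark | time |
|---|---|---|---|---|---|
| south-west | 5.0 × 10⁻⁴ M | 0.80 equiv | 1 mol% | run made earlier |  |
| south-east | 5.0 × 10⁻⁴ M | 0.80 equiv | 0.67 mol% | run made earlier |  |
| east | 5.0 × 10⁻⁴ M | 0.80 equiv | 1.5 mol% | run made earlier |  |
| Sunday's | 5.0 × 10⁻⁴ M | 0.800 equiv | 1 mol% | everything together at the start | 2.5 min |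
| Monday's | 5.0 × 10⁻⁴ M | 0.800 equiv (fed, over 2.0 min) | 1 mol% | all else is in the flask from the start; the feed brings no volume worth counting | 2.5 min |
| Wednesday's | 5.0 × 10⁻⁴ M (fed, over 2.0 min) | 0.800 equiv | 1 mol% | all else is in the flask from the start; the feed brings no volume worth counting | 2.5 min |

| run | time / s | target / % | substrate / % |
|---|---|---|---|
| south-west | 10.0 | 11.4 | 89.1 |
| south-west | 15.0 | 15.7 | 83.9 |
| south-west | 25.0 | 22.1 | 77.7 |
| south-west | 50.0 | 33.8 | 66.2 |
| south-west | 90.0 | 45.8 | 54.0 |
| south-east | 10.0 | 8.6 | 91.3 |
| south-east | 30.0 | 19.3 | 80.6 |
| south-east | 60.0 | 30.7 | 69.7 |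
| south-east | 80.0 | 35.8 | 64.4 |
| south-east | 120 | 44.7 | 55.6 |
| east | 10.0 | 15.3 | 84.1 |
| east | 30.0 | 32.0 | 68.5 |
| east | 60.0 | 44.9 | 55.6 |
| east | 80.0 | 50.4 | 49.1 |
| east | 120 | 60.5 | 40.0 |

(each reading ± 0.3 percentage points)

1. the flask that comes out highest in amount of target, in percent of the substrate charged, or "all alike" when all lie within 1.5 percentage points (Sunday's / Monday's / Wednesday's / all alike)
2. target at the end, in percent of the substrate charged, Sunday's
3. target at the end, in percent of the substrate charged, Monday's
4. target at the end, in percent of the substrate charged, Wednesday's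

- what was read earlier has a scatter of 0.3 percentage points, one standard deviation

The earlier runs share one reagent ratio, so they could not tell me which reagent carries the rate, and I reckoned the far end of the scale, with substrate setting the pace and coupling partner merely keeping up. I then laid out the times as a ladder. On the lowest rung stood a burst: the south-west run had 11.4 % of the charge as target at 10.0 s. Above it, the south-west readings from 50.0 s to 90.0 s gave a pseudo-first-order time of 2.27 min, my substrate half-life, at 1 mol% of catalyst. The feed time of 2.0 min lies below it, so in Wednesday's flask fed substrate piles up, and the asked time of 2.5 min lies just above it. Feeding into that decay and letting it run to the end, I reckoned 35.8 % target for Wednesday's. For Sunday's, I ran the last south-west reading on with the same half-life and reached 60.2 %. In Monday's flask the feed has delivered coupling partner worth 33.3 % of the substrate charge by 50.0 s, which is a ceiling on the target at that time and not a reckoning of it, so I put no figure of my own on Monday's.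

The forecast, which differs from me on Wednesday's, named Sunday's with 56.5 %, 44 % and 44 %, reckoning each feed “with the burst mostly wasted”.

The flasks gave 57.8 % for Sunday's, 56.0 % for Monday's and 32.0 % for Wednesday's, against my 60.2 % for Sunday's and 35.8 % for Wednesday's, and Sunday's came out highest.

    2 catalyst intermediate A ⇌ resting dimer (K = 1.50 × 10⁶ /M, k = 6480 /M/s)
    catalyst intermediate B ⇌ catalyst intermediate C (K = 0.366, k = 96.6 /s)
    coupling partner + free catalyst → catalyst intermediate A (k = 19900 /M/s)
    substrate + catalyst intermediate A → catalyst intermediate B (k = 3710 /M/s)
    catalyst intermediate C → free catalyst + target (k = 297 /s)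

In Wednesday's flask at 1.53 min, free catalyst had a half-life of 0.11 s by its step with coupling partner, while catalyst intermediate A had 0.61 s by its step with substrate, and substrate had 2.7 min by that same step, which is longer than my 2.27 min. Running Wednesday's 68.0 % of substrate on with my half-life gives 23.4 % at 6.0 min, and the same flask left until then holds 30.0 %.

The data are simulated with made-up constants; noise was put on by code.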